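## Structural features

Oppositin is a 5,7-dimethoxyflavone: benzo ring A is fused through C4a–C8a to the 4-pyranone ring C, which carries the phenyl ring B at C2. C6 of ring A is bonded to C6' of a second 4-pyranone, ring D, which has a methyl group at C2', a methoxy group at C3' and its carbonyl at C4' (the O-methylmaltol pattern). The molecule has no stereocentre. The C6–C6' axis lies between two methoxy groups on ring A but meets only O1' and C5'–H on ring D, so no configurationally stable axis is expected. The fragile groups are the two pyranones (vinylogous esters that hydroxide and hard nucleophiles open at C2 and C6'), the vinylogously acidic C2' methyl group, the 5-methoxy group peri to C4=O (lost to strong Lewis acids), and the electron-rich ring A (attacked by halogens and electrophilic oxidants). The real difficulties are the hindered C6–C6' bond together with the adjacent C3'/C4' oxygens of ring D, and fusing ring C so that ring D ends up at C6 and not at C8. The second is solved by symmetry: a 3,5-dimethoxyphenol that carries ring D at C4 has two equivalent positions ortho to the hydroxyl. The key step exploits the first: C3'–C4'–C5'–C6' with oxygen on both end carbons is the carbon chain of a 2,5-disubstituted furan, and C2' with its methyl group and O1' is a 1-hydroxyethyl side chain, so oxidative ring expansion of the furfuryl alcohol closes O1'–C6' and delivers ring D.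

## Logic of the disconnections

**27 to 25, then 23 + 24.** Ring C is cut at O1–C2 and at C2–C3. Both bonds come from one precursor, because an aryl ester beside an acetyl group rearranges under base to the 1,3-diketone 26 (new C2–C3 bond), and acid then closes O1–C2 with loss of water. This removes ring C and turns ring B into the acyl part of an ester; cutting the ester C–O bond gives 23 and 24. The forward step must enolize the acetyl group productively although the C2' methyl group is also acidic. The acyl transfer is intramolecular, and only the acetyl enolate can reach the ester.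

**23 to 20 + 21.** The C4–C4a bond is cut. In 20 the two ring A positions ortho to the hydroxyl are related by the local mirror plane through C6 and C8a, so C-acylation can give one product only and ring D must end up at C6. The gain is a symmetric benzene ring with one free position type. The forward step needs a Lewis acid strong enough for C-acylation that does not cleave methyl ethers and tolerates the basic carbonyl of ring D.

**20 to 19 to 18.** The O–benzyl bond at the future C8a oxygen is restored and the C3'–O–CH3 bond is cut. The benzyl ether keeps the C8a oxygen distinct from the two methoxy groups from the first step on. Methylating the enolic C3' hydroxyl while the phenol is masked avoids having to tell two acidic hydroxyl groups apart. The forward steps demand a debenzylation that spares the pyranone double bonds, and O-methylation of the hydroxypyranone.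

**18 to 16 to 15 to 14.** The C4'–O bond is cut, and the C5'=C6' unsaturation is traded for a methoxy group at C6'. Ring D of 18 is one oxidation level above an enone. The extra oxygen at C4' is placed by adding a peroxide oxygen across C4'=C5' (16) and rearranging with acid with loss of methanol; removing the ketal methyl of 15 leads back to 14. This reduces the 3-oxy-4-pyranone to a plain 2H-pyran-3(6H)-one. The oxidant must be nucleophilic so that ring A is not touched, and the ring must stay closed (hence the ketal) while base and then acid act on it.

**14 to 12 (key disconnection).** The O1'–C6' bond is cut, and the C3' and C6' carbonyl carbons are recognized as C2 and C5 of a furan. Oxidative ring expansion is the shortest way to a six-membered ring with methyl on C2', oxygen on C3' and the aryl group on C6'. Ring D becomes an aromatic furan with a 1-hydroxyethyl side chain. The ring closure does create a stereocentre at C6' beside the one carried at C2'. It is uncontrolled and both are erased at 18, so 12 can be racemic and 14 to 17 can be diastereomeric mixtures. The forward step must oxidize the furan and not ring A.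

**12 to 10 + 11.** The C2'–CH3 bond is cut. A formyl group can be carried through the metalation chemistry in masked form, and the carbinol, which is acid-sensitive on an electron-rich aryl furan, is then made last. The gain is an achiral aldehyde; the demand is a simple 1,2-addition.

**10 to 5 + 6.** The C6–C6' bond is cut. It joins a di-ortho-substituted, electron-rich arene to furan C5. With the arene as electrophile and a furylzinc as nucleophile, the leaving group fixes the site on ring A and the innate C5 acidity of a 2-substituted furan fixes the site on the furan. This replaces building the furan from a 1,4-diketone, which would start with acyl-anion addition of a hindered, deactivated benzaldehyde to a vinyl ketone and then need acid cyclodehydration next to a silyloxy group; that path is longer and its first step is doubtful. The forward step needs a catalyst for hindered coupling and the aldehyde masked as an acetal.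

**5 to 4 to 2 to 1.** The sulfonate S–O bond is cut, then the aryl oxygen is exchanged for the formyl carbon (peracid oxidation with aryl migration), then the O–benzyl bond is cut. In 1 the formyl carbon marks the ring D position and the only free hydroxyl is the future C8a oxygen, so no regioselective substitution of a 1,3,5-trioxygenated benzene is needed. The forward oxidation demands aryl migration over hydride migration, which the ortho and para oxygen substituents assure.

## Other disconnections considered

Alternative 1: The cut removes ring C from ring A at O1–C8a and C4–C4a. Ring A then appears as the C4a–C8a aryne generated from the silyl triflate A1, and C2–C4 with ring B come from 3-phenylpropiolic acid A2. In the forward key step CsF would unmask the aryne. The carboxylate oxygen of A2 should add at C8a, the aryne carbon remote from the C5 methoxy group. The aryl anion at C4a, stabilized inductively by that methoxy group, should then take over the acyl group to give the ortho-hydroxyaryl ynone A3, and a 6-endo-dig oxa-Michael closure would finish 27.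
- In its favour: both anchors of ring C are set in one operation, the regiochemistry follows the 3-alkoxyaryne rule, the conditions are nearly neutral and spare the C2' methyl group, and the product is one step from the target.
- Against it here: A1 is a pentasubstituted arene that would have to be made from 20 by ortho-halogenation, O-silylation, metalation with silyl migration and triflation, and the organolithium needed for the silyl migration is hard to reconcile with ring D. The aryl anion can be protonated by A2 before acyl transfer, and the phenoxide of A3 can close 5-exo as well as 6-endo under fluoride.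
- Comparison: on structure, this plan addresses ring C only and presupposes ring D, so it would replace steps 12 to 14 and not the furan strategy. On mechanism, its regiocontrol is the equal of the symmetry argument of the chosen plan, and it is the better plan in avoiding strong base next to the acidic C2' methyl group. On step economy, two steps from A1 to 27 beat three from 20 to 27, but the three or four steps from 20 to A1 reverse that advantage.

Alternative 2: Ring A is dismantled at C7–C8, C8a–C4a and C6–C7 into the cyclobutenone A4, which already carries ring D, and the silyloxyacetylene A5. Heating the two in toluene would open A4 to a vinylketene, which adds A5 in a [2+2] step; a second ring opening and 6π closure (Danheiser benzannulation) would give the phenol A6 with methoxy, free hydroxyl and silyl ether as three distinct oxygens.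
- In its favour: ring A is built regiospecifically with full differentiation under neutral thermal conditions, there is no electrophilic substitution on an electron-rich arene, and the silyl ether at the future C8a oxygen is removed by fluoride without hydrogenation.
- Against it here: A4 is a 4-heteroaryl cyclobutenone with a doubly activated C4–H, and its synthesis needs a finished ring D and is not obvious. The ketene from ring opening is conjugated with C5'=C6' of ring D, so intramolecular 6π closure onto ring D can compete with bimolecular capture by A5. After A6, O-methylation, desilylation and all of ring C remain.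
- Comparison: on structure, the chosen plan buys ring A with the same differentiation (benzyl against methyl) in the form of 1, so this alternative spends its key step on a ring that needs no synthesis. On mechanism, the pericyclic cascade is the equal of the chosen plan in regiochemical certainty and the better one in differentiating the oxygens without hydrogenolysis. On step economy it is longer, because ring D must first be made by some other method and about five steps follow A6.

Alternative 3: Ring A is cut at C5–C6 only, which gives the keto ester A7 with rings C and D finished and joined by a three-carbon keto chain. NaOMe in methanol would deprotonate the C6 methylene, flanked by the C7 ketone and ring D. The carbanion would attack the ester carbon C5 (Claisen-type 6-exo-trig closure), and enolization would give the 5,7-dihydroxyflavone A8; two O-methylations would lead to 27.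
- In its favour: a biomimetic aromatization with a strong driving force, no protecting groups, only one six-membered closure open to the C6 carbanion, and two steps from A7 to the target.
- Against it here: A7 holds two base-sensitive pyranones, one of them a 3-acyl-4-pyranone that methoxide can open at C8a or C2, a second acidic methylene at C8, and the acidic C2' methyl group. Assembling A7 from two pyranone halves through the keto linker is a multistep problem of its own, and exhaustive methylation has to overcome the chelated 5-hydroxyl.
- Comparison: on structure, it is the most convergent plan and the better one in protecting-group economy. On mechanism, the aromatizing Claisen condensation is as well founded as the furan ring expansion, but its chemoselectivity depends on a polycarbonyl substrate surviving methoxide, whereas the chosen plan applies base only to robust intermediates. On step economy, its end game is shorter than steps 10 to 14, while the way to A7 is likely to cost more than the five steps that lead to 12.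

Key step: step 6

## Route

Step 1
Reactants: 1 4-hydroxy-2,6-dimethoxybenzaldehyde
Product: 2 4-(benzyloxy)-2,6-dimethoxybenzaldehyde
Conditions: BnBr, K2CO3, DMF, rt
Reagents that add atoms: benzyl bromide, BrCc1ccccc1
Why: Williamson etherification of the only hydroxyl group; the benzyl ether marks the future C8a oxygen, survives peracid, organometallics, base and mild acid, and is removed later by neutral hydrogenolysis.

Step 2
Reactants: 2 4-(benzyloxy)-2,6-dimethoxybenzaldehyde
Product: 4 4-(benzyloxy)-2,6-dimethoxyphenol, via aryl formate 3 (not isolated)
Conditions: m-CPBA, CH2Cl2, 0 °C to rt; aq. NaHCO3 wash; K2CO3 (cat.), MeOH, N2, rt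
Reagents that add atoms: 3-chloroperoxybenzoic acid (m-CPBA), OOC(=O)c1cccc(Cl)c1
Why: Dakin-type Baeyer–Villiger oxidation; the ortho and para oxygen substituents make the aryl group migrate in preference to hydride, and the phenol stays masked as its formate until the peracid has been washed out, which prevents quinone formation.

Step 3
Reactants: 4 4-(benzyloxy)-2,6-dimethoxyphenol
Product: 5 4-(benzyloxy)-2,6-dimethoxyphenyl trifluoromethanesulfonate
Conditions: Tf2O, pyridine, CH2Cl2, 0 °C
Reagents that add atoms: trifluoromethanesulfonic anhydride, O=S(=O)(OS(=O)(=O)C(F)(F)F)C(F)(F)F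
Why: O-sulfonylation of the phenol; the triflate turns the carbon that carried the formyl group into a cross-coupling electrophile with unambiguous regiochemistry.

Step 4
Reactants: 5 4-(benzyloxy)-2,6-dimethoxyphenyl trifluoromethanesulfonate; 6 2-(furan-2-yl)-1,3-dioxolane
Product: 10 5-[4-(benzyloxy)-2,6-dimethoxyphenyl]furan-2-carbaldehyde, via lithiated furan acetal 7 (not isolated), via furylzinc chloride 8 (not isolated), via coupled acetal 9 (not isolated)
Conditions: 6, n-BuLi, THF, −78 °C; ZnCl2, −78 °C to rt; 5, Pd(OAc)2 (2 mol %), XPhos (4 mol %), THF, 60 °C; then 1 M HCl, THF, rt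
Reagents that add atoms: water, O
Why: Negishi coupling; the acetal-bearing furan is lithiated at C5, its only acidic ring position, and transmetalated to zinc, and the bulky biarylphosphine lets zerovalent palladium (formed in situ from Pd(OAc)2) insert into the hindered, electron-rich triflate. A 2-furylzinc reagent does not suffer the protodemetalation that plagues 2-furylboron reagents, and the acidic work-up hydrolyses the acetal to the aldehyde.

Step 5
Reactants: 10 5-[4-(benzyloxy)-2,6-dimethoxyphenyl]furan-2-carbaldehyde; 11 methylmagnesium bromide
Product: 12 racemic 1-{5-[4-(benzyloxy)-2,6-dimethoxyphenyl]furan-2-yl}ethanol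
Conditions: 11, THF, −20 to 0 °C; aq. NH4Cl
Reagents that add atoms: none
Why: Grignard 1,2-addition to the aldehyde; the new carbinol centre is formed racemic on purpose, because C2' becomes sp2 in step 9, and the neutral quench protects the acid-sensitive furfuryl alcohol.

Step 6
Reactants: 12 racemic 1-{5-[4-(benzyloxy)-2,6-dimethoxyphenyl]furan-2-yl}ethanol
Product: 14 6-[4-(benzyloxy)-2,6-dimethoxyphenyl]-6-hydroxy-2-methyl-2H-pyran-3(6H)-one (racemic mixture of C6 epimers), via Z-enedione 13 (not isolated)
Conditions: m-CPBA (1.1 equiv), NaHCO3, CH2Cl2, 0 °C
Reagents that add atoms: 3-chloroperoxybenzoic acid (m-CPBA), OOC(=O)c1cccc(Cl)c1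
Why: The peracid transfers oxygen to a ring C=C bond of the electron-rich 2,5-disubstituted furan, and the furan oxygen opens the resulting epoxide so that the ring unravels to the Z-enedione 13, in which the former furan carbons C2 and C5 are the C3' and C6' carbonyl groups. The secondary hydroxyl then adds to the aryl ketone carbonyl in a 6-exo-trig hemiketalization, which forms O1'–C6' and closes ring D as the 6-hydroxy-2H-pyran-3(6H)-one. The closest known reaction type is the Achmatowicz rearrangement of 5-substituted furfuryl alcohols. Epoxidation at either furan double bond leads to the same enedione, so there is no regiochemical issue. C6' is a new but uncontrolled stereocentre, set under thermodynamic (anomeric) control relative to the racemic C2' centre; both become sp2 in step 9, so the epimer mixture is carried on. The selectivity needed is chemoselectivity for the furan over the trioxygenated benzene ring, the benzyl ether and the product enone. It is secured because the furan is the most nucleophilic π system, the 2,6-dimethoxyaryl ring is twisted out of conjugation and hindered at its own free positions, one equivalent of oxidant is used at 0 °C, and a peracid, unlike a halogen oxidant, does not substitute the arene. Solid NaHCO3 keeps the acid by-product from ionizing the tertiary benzylic hemiketal.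

Step 7
Reactants: 14 6-[4-(benzyloxy)-2,6-dimethoxyphenyl]-6-hydroxy-2-methyl-2H-pyran-3(6H)-one
Product: 15 6-[4-(benzyloxy)-2,6-dimethoxyphenyl]-6-methoxy-2-methyl-2H-pyran-3(6H)-one (racemic mixture of diastereomers)
Conditions: MeOH, PPTS (cat.), 3 Å molecular sieves, 0 °C to rt
Reagents that add atoms: methanol, CO
Why: Acid-catalysed ketal exchange through the C6' oxocarbenium ion, which the ring oxygen and the trioxygenated aryl group stabilize so well that a weak acid suffices; any open-chain 13 in equilibrium with 14 is drawn into the same ketal. The methyl ketal prevents ring opening to the enedione under the basic conditions of step 8.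

Step 8
Reactants: 15 6-[4-(benzyloxy)-2,6-dimethoxyphenyl]-6-methoxy-2-methyl-2H-pyran-3(6H)-one
Product: 16 2-[4-(benzyloxy)-2,6-dimethoxyphenyl]-2-methoxy-4-methyl-3,7-dioxabicyclo[4.1.0]heptan-5-one (mixture of diastereomers)
Conditions: 30% H2O2, NaOH (cat.), MeOH, 0 °C
Reagents that add atoms: hydrogen peroxide, OO
Why: Weitz–Scheffer epoxidation; hydroperoxide adds to C5' of the enone and the enolate closes onto oxygen, which places the future C4' oxygen, and a nucleophilic oxidant leaves the electron-rich arene and the benzyl ether alone. The configuration of the epoxide is irrelevant because all ring D centres are lost in step 9.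

Step 9
Reactants: 16 2-[4-(benzyloxy)-2,6-dimethoxyphenyl]-2-methoxy-4-methyl-3,7-dioxabicyclo[4.1.0]heptan-5-one
Product: 18 6-[4-(benzyloxy)-2,6-dimethoxyphenyl]-3-hydroxy-2-methyl-4H-pyran-4-one, via diosphenol 17 (not isolated)
Conditions: p-TsOH·H2O (0.3 equiv), MeOH, 60 °C
Reagents that add atoms: none
Why: Acid opens the epoxide at C5', the carbon remote from the ketone, and loss of the C4' proton gives the enolized 1,2-dione 17; ionization of the C6' ketal, loss of methanol and enolization toward C2' then give the 3-hydroxy-4-pyranone as the thermodynamic sink, the sequence known for maltol-type pyranones. Methanol as solvent keeps the ketal closed until the oxygen is fixed at C4', so that an open-chain aryl ketone cannot divert the oxygen to C5'.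

Step 10
Reactants: 18 6-[4-(benzyloxy)-2,6-dimethoxyphenyl]-3-hydroxy-2-methyl-4H-pyran-4-one
Product: 19 6-[4-(benzyloxy)-2,6-dimethoxyphenyl]-3-methoxy-2-methyl-4H-pyran-4-one
Conditions: MeI, K2CO3, acetone, 50 °C
Reagents that add atoms: iodomethane, CI
Why: O-methylation of the acidic enolic hydroxyl of the 3-hydroxy-4-pyranone; it is the only free hydroxyl, since the phenol is still benzylated.

Step 11
Reactants: 19 6-[4-(benzyloxy)-2,6-dimethoxyphenyl]-3-methoxy-2-methyl-4H-pyran-4-one
Product: 20 6-(4-hydroxy-2,6-dimethoxyphenyl)-3-methoxy-2-methyl-4H-pyran-4-one
Conditions: H2 (1 atm), 10% Pd/C, EtOAc–MeOH, rt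
Reagents that add atoms: none
Why: Hydrogenolysis of the benzyl aryl ether under neutral conditions; the 4-pyranone is a vinylogous ester with aromatic character and is not reduced at one atmosphere, as in the routine debenzylation of O-benzylmaltol derivatives.

Step 12
Reactants: 20 6-(4-hydroxy-2,6-dimethoxyphenyl)-3-methoxy-2-methyl-4H-pyran-4-one; 21 acetic anhydride
Product: 23 6-(3-acetyl-4-hydroxy-2,6-dimethoxyphenyl)-3-methoxy-2-methyl-4H-pyran-4-one, via difluoroboron chelate 22 (not isolated)
Conditions: 21, BF3·OEt2, 70 °C; then aq. NaOAc, MeOH, 60 °C
Reagents that add atoms: none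
Why: BF3-mediated Friedel–Crafts/Fries C-acetylation ortho to the phenol, as for 3,5-dimethoxyphenol itself. The two ortho positions of 20 are equivalent, so a single ketone forms, and it is trapped as the difluoroboron chelate, which stops a second acylation and is hydrolysed in the work-up. BF3 does not cleave aryl methyl ethers under these conditions.

Step 13
Reactants: 23 6-(3-acetyl-4-hydroxy-2,6-dimethoxyphenyl)-3-methoxy-2-methyl-4H-pyran-4-one; 24 benzoyl chloride
Product: 25 2-acetyl-3,5-dimethoxy-4-(5-methoxy-6-methyl-4-oxo-4H-pyran-2-yl)phenyl benzoate
Conditions: 24, pyridine, DMAP (cat.), CH2Cl2, rt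
Reagents that add atoms: none
Why: Acyl-transfer-catalysed O-benzoylation of the only hydroxyl group; the ester brings C2 and ring B next to the acetyl group.

Step 14
Reactants: 25 2-acetyl-3,5-dimethoxy-4-(5-methoxy-6-methyl-4-oxo-4H-pyran-2-yl)phenyl benzoate
Product: 27 oppositin, via beta-diketone 26 (not isolated)
Conditions: KOt-Bu, THF, 0 °C to rt; AcOH quench; then AcOH, H2SO4 (cat.), 90 °C
Reagents that add atoms: none
Why: Baker–Venkataraman rearrangement followed by acid cyclodehydration; the acetyl enolate attacks the neighbouring benzoate intramolecularly (C2–C3), whereas an anion at the C2' methyl group cannot reach the ester and only returns on protonation. Acid then closes O1–C2 with loss of water, and a bulky, non-nucleophilic base followed by acid spares both pyranones.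

## Compound list

1 | 4-hydroxy-2,6-dimethoxybenzaldehyde | COc1cc(O)cc(OC)c1C=O | starting material
2 | 4-(benzyloxy)-2,6-dimethoxybenzaldehyde | COc1cc(OCc2ccccc2)cc(OC)c1C=O | intermediate
3 | 4-(benzyloxy)-2,6-dimethoxyphenyl formate | COc1cc(OCc2ccccc2)cc(OC)c1OC=O | intermediate
4 | 4-(benzyloxy)-2,6-dimethoxyphenol | COc1cc(OCc2ccccc2)cc(OC)c1O | intermediate
5 | 4-(benzyloxy)-2,6-dimethoxyphenyl trifluoromethanesulfonate | COc1cc(OCc2ccccc2)cc(OC)c1OS(=O)(=O)C(F)(F)F | intermediate
6 | 2-(furan-2-yl)-1,3-dioxolane | C1COC(O1)c1ccco1 | starting material
7 | [5-(1,3-dioxolan-2-yl)furan-2-yl]lithium | [Li]c1ccc(C2OCCO2)o1 | intermediate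
8 | chloro[5-(1,3-dioxolan-2-yl)furan-2-yl]zinc | Cl[Zn]c1ccc(C2OCCO2)o1 | intermediate
9 | 2-{5-[4-(benzyloxy)-2,6-dimethoxyphenyl]furan-2-yl}-1,3-dioxolane | COc1cc(OCc2ccccc2)cc(OC)c1-c1ccc(C2OCCO2)o1 | intermediate
10 | 5-[4-(benzyloxy)-2,6-dimethoxyphenyl]furan-2-carbaldehyde | COc1cc(OCc2ccccc2)cc(OC)c1-c1ccc(C=O)o1 | intermediate
11 | methylmagnesium bromide | C[Mg]Br | starting material
12 | racemic 1-{5-[4-(benzyloxy)-2,6-dimethoxyphenyl]furan-2-yl}ethanol | CC(O)c1ccc(-c2c(OC)cc(OCc3ccccc3)cc2OC)o1 | intermediate
13 | racemic (Z)-1-[4-(benzyloxy)-2,6-dimethoxyphenyl]-5-hydroxyhex-2-ene-1,4-dione | CC(O)C(=O)/C=C\C(=O)c1c(OC)cc(OCc2ccccc2)cc1OC | intermediate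
14 | 6-[4-(benzyloxy)-2,6-dimethoxyphenyl]-6-hydroxy-2-methyl-2H-pyran-3(6H)-one, racemic mixture of C6 epimers | CC1OC(O)(c2c(OC)cc(OCc3ccccc3)cc2OC)C=CC1=O | intermediate
15 | 6-[4-(benzyloxy)-2,6-dimethoxyphenyl]-6-methoxy-2-methyl-2H-pyran-3(6H)-one, racemic mixture of diastereomers | CC1OC(OC)(c2c(OC)cc(OCc3ccccc3)cc2OC)C=CC1=O | intermediate
16 | 2-[4-(benzyloxy)-2,6-dimethoxyphenyl]-2-methoxy-4-methyl-3,7-dioxabicyclo[4.1.0]heptan-5-one, racemic mixture of diastereomers | CC1OC(OC)(c2c(OC)cc(OCc3ccccc3)cc2OC)C2OC2C1=O | intermediate
17 | 6-[4-(benzyloxy)-2,6-dimethoxyphenyl]-4-hydroxy-6-methoxy-2-methyl-2H-pyran-3(6H)-one, racemic mixture of diastereomers | CC1OC(OC)(c2c(OC)cc(OCc3ccccc3)cc2OC)C=C(O)C1=O | intermediate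
18 | 6-[4-(benzyloxy)-2,6-dimethoxyphenyl]-3-hydroxy-2-methyl-4H-pyran-4-one | Cc1oc(-c2c(OC)cc(OCc3ccccc3)cc2OC)cc(=O)c1O | intermediate
19 | 6-[4-(benzyloxy)-2,6-dimethoxyphenyl]-3-methoxy-2-methyl-4H-pyran-4-one | COc1c(C)oc(-c2c(OC)cc(OCc3ccccc3)cc2OC)cc1=O | intermediate
20 | 6-(4-hydroxy-2,6-dimethoxyphenyl)-3-methoxy-2-methyl-4H-pyran-4-one | COc1c(C)oc(-c2c(OC)cc(O)cc2OC)cc1=O | intermediate
21 | acetic anhydride | CC(=O)OC(C)=O | starting material
22 | difluoroboron O,O-chelate of 23 (boron bridges the phenolic oxygen and the acetyl oxygen in a six-membered ring) | COc1c(C)oc(-c2c(OC)cc3O[B-](F)(F)[O+]=C(C)c3c2OC)cc1=O | intermediate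
23 | 6-(3-acetyl-4-hydroxy-2,6-dimethoxyphenyl)-3-methoxy-2-methyl-4H-pyran-4-one | COc1c(C)oc(-c2c(OC)cc(O)c(C(C)=O)c2OC)cc1=O | intermediate
24 | benzoyl chloride | O=C(Cl)c1ccccc1 | starting material
25 | 2-acetyl-3,5-dimethoxy-4-(5-methoxy-6-methyl-4-oxo-4H-pyran-2-yl)phenyl benzoate | COc1c(C)oc(-c2c(OC)cc(OC(=O)c3ccccc3)c(C(C)=O)c2OC)cc1=O | intermediate
26 | 1-[6-hydroxy-2,4-dimethoxy-3-(5-methoxy-6-methyl-4-oxo-4H-pyran-2-yl)phenyl]-3-phenylpropane-1,3-dione | COc1c(C)oc(-c2c(OC)cc(O)c(C(=O)CC(=O)c3ccccc3)c2OC)cc1=O | intermediate
27 | oppositin, 5,7-dimethoxy-6-(5-methoxy-6-methyl-4-oxo-4H-pyran-2-yl)-2-phenyl-4H-chromen-4-one | COc1cc2oc(-c3ccccc3)cc(=O)c2c(OC)c1-c1cc(=O)c(OC)c(C)o1 | target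

## Step count and least certain steps

Total: 14 steps. Longest linear sequence: 14 steps, from 1 to 27; compounds 6, 11, 21 and 24 are purchased.

**Step 6 (key step).** The most likely failure is loss of chemoselectivity, with the peracid also attacking the trioxygenated ring or the product. A second is incomplete ring closure: a ketone on a di-ortho-substituted aryl group hemiketalizes reluctantly, and the open Z-enedione can isomerize to the E form, which cannot cyclize. The fallback sets out from 12. Sensitized photooxygenation (O2, tetraphenylporphyrin, visible light, CH2Cl2, −78 °C) should add singlet oxygen to the furan in a [4+2] step, to which a trialkoxybenzene is inert. This would give the endoperoxide 1-[4-(benzyloxy)-2,6-dimethoxyphenyl]-4-(1-hydroxyethyl)-2,3,7-trioxabicyclo[2.2.1]hept-5-ene F1. Dimethyl sulfide would reduce it at low temperature under neutral conditions to 13, which closes to 14, where the route is rejoined.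

**Step 4.** Oxidative addition into the di-ortho-substituted, electron-rich triflate may be slow, so that homocoupling of the furylzinc or S–O cleavage of the triflate by the organometallic takes over. The fallback sets out from 5 and reverses the polarity. Miyaura borylation (B2pin2, KOAc, Pd(OAc)2, SPhos, dioxane, 80 °C) would give 2-[4-(benzyloxy)-2,6-dimethoxyphenyl]-4,4,5,5-tetramethyl-1,3,2-dioxaborolane F2. Suzuki–Miyaura coupling of this electron-rich boronate with purchased 5-bromofuran-2-carbaldehyde, a reactive electron-poor bromide (Pd(OAc)2, SPhos, K3PO4, toluene–water, 60 °C), comes back to the route at 10.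

**Step 7.** The C6' oxocarbenium ion may lose the C2' proton instead of taking up methanol, which drains material into an aromatic 3-hydroxypyrylium species, or open-chain material may isomerize at the double bond. The fallback sets out from 14 and alkylates the hemiketal oxygen instead of substituting at carbon: Purdie methylation (MeI, Ag2O, CH2Cl2, rt) gives 15 directly without any cationic intermediate; no new compound is made (F0).

**Step 8.** Conjugate addition of hydroperoxide at C5' is retarded by the neighbouring quaternary, aryl-bearing C6', and prolonged exposure to hydroxide may then degrade the ketone. The fallback sets out from 15 and replaces nucleophilic by hydroxyl-directed epoxidation. Luche reduction (NaBH4, CeCl3·7H2O, MeOH, −78 °C) would give the allylic alcohol 6-[4-(benzyloxy)-2,6-dimethoxyphenyl]-6-methoxy-2-methyl-3,6-dihydro-2H-pyran-3-ol F3. Epoxidation with VO(acac)2 and t-BuOOH would give 2-[4-(benzyloxy)-2,6-dimethoxyphenyl]-2-methoxy-4-methyl-3,7-dioxabicyclo[4.1.0]heptan-5-ol F4, and Dess–Martin oxidation would return to the route at 16.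

**Step 9.** Opening of the epoxide with cationic character at C5' may trigger a 1,2-shift of the electron-rich aryl group from C6', or premature cleavage of the ketal may steer the oxygen to C5'. The fallback sets out from 15 and avoids the epoxide. Dihydroxylation (OsO4 cat., N-methylmorpholine N-oxide, acetone–water) would give 6-[4-(benzyloxy)-2,6-dimethoxyphenyl]-4,5-dihydroxy-6-methoxy-2-methyloxan-3-one F5. In acidic methanol (p-TsOH, 60 °C) this would lose the C5' hydroxyl by β-elimination through the enol of the ketone, without a cation at C5', and then methanol, returning to the route at 18.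

**Step 12.** The Lewis acid may be sequestered by the basic ring D carbonyl so that the reaction stalls at the O-acetate, or forcing conditions may cleave the methoxy group next to the new chelated ketone. The fallback sets out from 20 and builds ring C without an acetophenone. Iodination ortho to the hydroxyl (N-iodosuccinimide, 1 equiv, MeCN, 0 °C) would give 6-(4-hydroxy-3-iodo-2,6-dimethoxyphenyl)-3-methoxy-2-methyl-4H-pyran-4-one F6. Carbonylative coupling with phenylacetylene under CO (1 atm) with the divalent palladium precatalyst PdCl2(PPh3)2 in Et2NH at 80 °C would give the alkynyl ketone, which closes 6-endo to the flavone, returning to the route at 27 and replacing steps 12 to 14.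

## Further compounds

F1 | step 6 | 1-[4-(benzyloxy)-2,6-dimethoxyphenyl]-4-(1-hydroxyethyl)-2,3,7-trioxabicyclo[2.2.1]hept-5-ene (mixture of stereoisomers) | CC(O)C12OOC(O1)(C=C2)c1c(OC)cc(OCc2ccccc2)cc1OC
F2 | step 4 | 2-[4-(benzyloxy)-2,6-dimethoxyphenyl]-4,4,5,5-tetramethyl-1,3,2-dioxaborolane | COc1cc(OCc2ccccc2)cc(OC)c1B1OC(C)(C)C(C)(C)O1
F0 | step 7 | none | none
F3 | step 8 | 6-[4-(benzyloxy)-2,6-dimethoxyphenyl]-6-methoxy-2-methyl-3,6-dihydro-2H-pyran-3-ol (mixture of diastereomers) | CC1OC(OC)(c2c(OC)cc(OCc3ccccc3)cc2OC)C=CC1O
F4 | step 8 | 2-[4-(benzyloxy)-2,6-dimethoxyphenyl]-2-methoxy-4-methyl-3,7-dioxabicyclo[4.1.0]heptan-5-ol (mixture of diastereomers) | CC1OC(OC)(c2c(OC)cc(OCc3ccccc3)cc2OC)C2OC2C1O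
F5 | step 9 | 6-[4-(benzyloxy)-2,6-dimethoxyphenyl]-4,5-dihydroxy-6-methoxy-2-methyloxan-3-one (mixture of diastereomers) | CC1OC(OC)(c2c(OC)cc(OCc3ccccc3)cc2OC)C(O)C(O)C1=O
F6 | step 12 | 6-(4-hydroxy-3-iodo-2,6-dimethoxyphenyl)-3-methoxy-2-methyl-4H-pyran-4-one | COc1c(C)oc(-c2c(OC)cc(O)c(I)c2OC)cc1=O
A1 | alternative 1 | 3,5-dimethoxy-4-(5-methoxy-6-methyl-4-oxo-4H-pyran-2-yl)-2-(trimethylsilyl)phenyl trifluoromethanesulfonate | COc1cc(OS(=O)(=O)C(F)(F)F)c([Si](C)(C)C)c(OC)c1-c1cc(=O)c(OC)c(C)o1
A2 | alternative 1 | 3-phenylpropiolic acid | OC(=O)C#Cc1ccccc1
A3 | alternative 1 | 1-[6-hydroxy-2,4-dimethoxy-3-(5-methoxy-6-methyl-4-oxo-4H-pyran-2-yl)phenyl]-3-phenylprop-2-yn-1-one | COc1cc(O)c(C(=O)C#Cc2ccccc2)c(OC)c1-c1cc(=O)c(OC)c(C)o1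
A4 | alternative 2 | racemic 3-methoxy-4-(5-methoxy-6-methyl-4-oxo-4H-pyran-2-yl)cyclobut-2-en-1-one | COC1=CC(=O)C1c1cc(=O)c(OC)c(C)o1
A5 | alternative 2 | (ethynyloxy)triisopropylsilane | C#CO[Si](C(C)C)(C(C)C)C(C)C
A6 | alternative 2 | 3-methoxy-2-(5-methoxy-6-methyl-4-oxo-4H-pyran-2-yl)-5-(triisopropylsilyloxy)phenol | COc1cc(O[Si](C(C)C)(C(C)C)C(C)C)cc(O)c1-c1cc(=O)c(OC)c(C)o1
A7 | alternative 3 | methyl 2-[3-(5-methoxy-6-methyl-4-oxo-4H-pyran-2-yl)-2-oxopropyl]-4-oxo-6-phenyl-4H-pyran-3-carboxylate | COC(=O)c1c(CC(=O)Cc2cc(=O)c(OC)c(C)o2)oc(-c2ccccc2)cc1=O
A8 | alternative 3 | 5,7-dihydroxy-6-(5-methoxy-6-methyl-4-oxo-4H-pyran-2-yl)-2-phenyl-4H-chromen-4-one | Oc1cc2oc(-c3ccccc3)cc(=O)c2c(O)c1-c1cc(=O)c(OC)c(C)o1
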